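(The numbers in the tables were generated by integration with constants of no real substance, noise included.)

**Small charge.** A small charge, 0.19 M of starting material in the east run, still sent 61.1% of the second substrate into cross product; the 0.42 M of the north run sent 74.2%.

in all of them: coupling partner 0.308 M

|  | starting material | second substrate | protic impurity | remark | time |
|---|---|---|---|---|---|
| south | 0.28 M | 0.056 M | 0.028 M | run made earlier |  |
| east | 0.19 M | 0.056 M | 0.028 M | run made earlier |  |
| north | 0.42 M | 0.056 M | 0.028 M | run made earlier |  |
| north-east | 0.28 M | 0.028 M | 0.028 M | run made earlier |  |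
| violet | 0.28 M (fed, over 5.0 min) | 0.0560 M | 0.0280 M | all else is in the flask from the start; the feed brings no volume worth counting | 6.0 min |
| ochre | 0.28 M (in portions, 2, over 5.0 min) | 0.0560 M | 0.0280 M | first portion at the start, last at 5.0 min | 6.0 min |
| blue | 0.28 M | 0.0560 M (fed, over 5.0 min) | 0.0280 M | all else is in the flask from the start; the feed brings no volume worth counting | 6.0 min |
| grey | 0.28 M | 0.0560 M | 0.0280 M | everything together at the start | 6.0 min |

| run | time / min | target / % | cross product / % |
|---|---|---|---|
| south | 0.500 | 10.8 | 13.0 |
| south | 1.00 | 9.7 | 13.6 |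
| south | 1.50 | 8.6 | 13.6 |
| south | 2.00 | 8.6 | 13.5 |
| south | 2.50 | 8.8 | 13.2 |
| south | 3.00 | 8.4 | 13.7 |
| south | 4.00 | 8.9 | 13.2 |
| east | 0.250 | 9.7 | 16.2 |
| east | 0.417 | 10.9 | 17.0 |
| east | 0.667 | 11.1 | 17.7 |
| east | 1.00 | 9.5 | 17.4 |
| east | 1.50 | 9.4 | 17.6 |
| east | 2.50 | 8.5 | 18.0 |
| east | 4.00 | 8.9 | 18.0 |
| north | 0.200 | 9.4 | 9.5 |
| north | 0.500 | 10.7 | 10.1 |
| north | 1.00 | 9.4 | 10.9 |
| north | 1.50 | 8.2 | 9.4 |
| north | 2.00 | 8.3 | 10.1 |
| north | 3.00 | 8.5 | 9.8 |
| north | 4.00 | 8.5 | 10.0 |
| north-east | 0.250 | 10.9 | 7.3 |
| north-east | 0.500 | 12.4 | 6.7 |
| north-east | 1.00 | 11.0 | 6.7 |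
| north-east | 2.00 | 8.9 | 6.9 |
| north-east | 4.00 | 9.2 | 6.9 |

(scatter of a reading: 0.3 percentage points)

- the flask with the highest share of target in target plus cross product ("all alike" if they lie within 1.5 percentage points) (violet / ochre / blue / grey / all alike)
- share of target in target plus cross product at the end, violet
- share of target in target plus cross product at the end, ochre
- share of target in target plus cross product at the end, blue
- share of target in target plus cross product at the end, grey

- the numbers in the tables scatter by 0.3 percentage points (one standard deviation)

**Cross ratio.** South's late readings put f, the share of second substrate found as cross product, at 67.3%. I kept the cross ratio s, a selectivity factor, at 2.26: f over 1−f, divided by starting material per coupling partner. East and north gave 2.54 and 2.11. South's late readings held target at 8.65% and cross product at 13.5%, so I reckoned grey at 39.1%.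

**Violet bracket.** South's highest target reading stood at 0.500 min, and I took that time as the coupling window. Violet's feed would average 0.0140 M in it, so I scaled target down to 0.433%. Counting the whole charge of second substrate as cross product, 20.0%, I reckoned violet's share at 2.12%. With coupling partner at its charge, s gave violet cross product 1.86% and a share of 18.8%. Going round with coupling partner at 0.5 of its charge gave violet 3.41%, so I committed to a violet share of 11.3%.

**Other flasks.** For ochre I counted the first portion as the one that reacted: s on it gave cross product 10.1%, with target 4.33% from that portion, so a share of 29.9%. For blue, south's late target with the whole charge of second substrate counted as cross product gave 30.2%. Grey led my reckoning.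

**The forecast.** It gave blue: violet 30%, ochre 36%, blue 93%, grey 39%, holding that “All chemistry ends within about 0.3 min.” Its grey matched mine; its violet stood above my bracket.

**Flask result.** Grey was highest at 39.0%, above blue 33.7%, ochre 29.1% and violet 10.1%.

    starting material + coupling partner → target (k = 0.0590 L mol⁻¹ s⁻¹)
    second substrate + coupling partner → second product (k = 0.400 L mol⁻¹ s⁻¹)
    starting material + second substrate → cross product (k = 0.750 L mol⁻¹ s⁻¹)
    target ⇌ isomer of the product (K = 1.10, k = 0.0260 s⁻¹)
    coupling partner → decomposed reagent (k = 0.0550 s⁻¹)
    coupling partner + protic impurity → quenched reagent (k = 0.810 L mol⁻¹ s⁻¹)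

**Ratio again.** Violet ended with 0.0434 M of second product and cross product at 4.51%, against the 3.41% I had from s. For ochre, s had given 10.1%; the flask held 10.7%. For a neighbour of grey charged with 0.22 M of second substrate, s gave 52.8%, and that flask held 52.2%.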